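# Proposed total synthesis of CNP0279880.0 by benzannulation of ring F onto an ethynyl ether

## The problem

The target is a hexadecahydroxy phlorotannin of six benzene rings with no stereocentre. The central ring C carries aryl ether oxygens on the neighbouring carbons C1, C2 and C3 and a hydroxyl at C5. The C1 and C3 oxygens each hold a biaryl (ring B joined to ring A, ring D joined to ring E). The C2 oxygen holds the pyrogallol ring F (ether at F1, hydrogens at F2 and F6, oxygens at F3, F4 and F5).

The two biaryl bonds are flanked by four ortho oxygens, but rings A and E are symmetric about the axis, so the axes are not stereogenic. The task is therefore one of connectivity and oxygen placement, not of stereocontrol. The two biaryl arms are identical, so one biaryl phenol used twice supplies twelve of the sixteen oxygens.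

The free polyphenol, with its pyrogallol and phloroglucinol units, autoxidises readily, above all in base. The oxygens must therefore travel as alkyl ethers that can be removed together under acidic, oxygen-free conditions which the diaryl ethers survive.

The hardest bond is the ether between C2 and F1. The C2 oxygen lies between two bulky biaryloxy groups, each with methoxy groups ortho to its own ether, so any reaction that must bring a whole aryl ring up to this oxygen is disfavoured. The way round this lies in the pattern of ring F: the F1 ether oxygen is meta to the F3 oxygen, F4 and F5 carry the other two contiguous oxygens, and F2 and F6 carry hydrogen. This is the pattern that arises when an aryl ethynyl ether (F1 and F2) is joined to a 3,4-dialkoxycyclobut-2-enone (F3 to F6). Ring F can thus be grown on the C2 oxygen after that oxygen has only had to capture a two-carbon electrophile.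

## Retrosynthesis

**Unmasking.** Target 26 is traced back to 25, in which fourteen phenols are methyl ethers, the F5 oxygen is an isopropyl ether and only the F3 hydroxyl is free. Fifteen alkyl–oxygen bonds are cut. Methyl ethers are preferred to benzyl ethers because they survive oxidative coupling, butyllithium, hot carbonate, hydrogenation, diazotisation and thermolysis alike. The isopropyl group comes in with the squarate-derived partner and is cleaved by the same reagent. The forward step needs a Lewis acid that removes all fifteen alkyl groups without touching diaryl ether or biaryl bonds.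

**Ring F.** Compound 25 is cut at F2–F3 and F1–F6 into ethynyl ether 15 and racemic 3-isopropoxy-4-methoxycyclobut-2-en-1-one 20. The neighbouring cut, through the C2–O–F1 ether, would ask the most hindered oxygen of the molecule (in phenol 10) to meet an unactivated, electron-rich trioxygenated arene. The chosen cut asks it only to carry a triple bond. Compound 15 lacks ring F altogether and 20 is a four-carbon piece that already holds the F3, F4 and F5 oxygens in the right order. The forward reaction must join ketene and alkyne in one orientation and must run in a temperature window that the ynol ether survives.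

**The ynol ether.** Compound 15 is cut at the O–C(sp) bond, through (E)-1,2-dichlorovinyl ether 12, to phenol 10 and trichloroethylene 11. No other two-carbon electrophile is as small or as well matched to a phenoxide. The precursor 10 is a stable phenol, and the forward sequence needs only addition to dichloroacetylene generated in the flask, then elimination and halogen–lithium exchange.

**The cyclobutenone.** Compound 20 is traced through alcohol 19 and semisquarate 18 to diisopropyl squarate 16, that is, two hydride reductions and one O-methylation. The isopropyl ester is chosen over the methyl ester because the isopropyl semisquarate is the well-behaved member of its class. The second reduction must take place at the ketone carbonyl next to the alkoxy-bearing carbon and not at the vinylogous ester carbonyl, since this decides the oxygen pattern of ring F.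

**Ring C.** Phenol 10 is traced through aniline 8 to nitro compound 7, which is cut at the O–C1 and O–C3 ether bonds into two molecules of biaryl phenol 5 and 3,5-difluoro-4-nitroanisole 6. A copper-mediated double coupling on a 2,6-dihalophenol would have no activation and two hindered partners. The nitro group activates both fluorides and sits on the carbon where the C2 oxygen is needed. The price is a nitro-to-hydroxyl exchange through a diazonium ion in a molecule full of electron-rich rings.

**The biaryl phenol.** Compound 5 is cut at its C–O bond to hexamethoxybiphenyl 2 (lithiation between two methoxy groups, borylation, oxidation), and 2 at the biaryl bond to two molecules of 1,3,5-trimethoxybenzene 1 (oxidative dimerisation). A cross-coupling of two differently oxygenated rings would give 5 without a statistical step but would need several steps and a tetra-ortho-substituted coupling. The chosen sequence takes two steps from a cheap arene and requires only mono-functionalisation of one of four equivalent positions.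

## Roads not taken

**Alternative 1:** The cut is at the two ether bonds O–C1 and O–C3 of ring C, with ring C brought in as a quinone.
- Forward key step: two equivalents of the phenoxide of 5 add to the chlorine-bearing carbons of 2,6-dichloro-1,4-benzoquinone A2 and expel chloride, with no ring closure, to give bis(biaryloxy)quinone A1.
- Merits: both remaining oxygens of ring C (at C2 and C5) are in place from the start and the conditions are mild. Reduction of A1 and methylation of the unhindered C5 oxygen would lead into 10 in about three operations, the same count as steps 3 to 5, and without a diazonium ion.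
- Weak points: the phenoxide of 5 is a strong electron donor and A2 a strong acceptor, so electron transfer competes with substitution. The methoxy-rich rings can also attack through carbon, and A1 remains a Michael acceptor at its two free ring positions. Nothing in this road deals with ring F, so the hindered C2 oxygen would still have to be arylated.
- Comparison: for ring C alone this road is at least as short as the chosen one and avoids the nitro-to-hydroxyl exchange, the weakest supporting step of the chosen plan. The chosen plan sets against this a fluoride displacement on a nitroarene, which has no redox channel, and a key step aimed at the very bond that this road leaves open.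

**Alternative 2:** The cut runs through ring B itself, with the B2–B3 bond formed last, so that ring B is grown on ring A.
- Forward key step: heating the 4-(1-methoxyvinyl)cyclobutenone A4 in toluene opens the four-membered ring to a dienylketene, whose 6π closure gives biaryl A3 (a Moore-type ring expansion). In A3 the B2 hydroxyl is free and the B5 oxygen is set apart as a methoxymethyl ether.
- Merits: all six substituents of ring B are fixed by the order of additions to a squarate ester. The B5 oxygen is differentiated by construction, so methylation and acetal removal would give 5 with no statistical step.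
- Weak points: A4 needs two successive organolithium additions to a squarate with regiocontrol in the second, protection of a tertiary alkoxide and then the thermolysis, and A3 needs two further operations to reach 5. That is six or seven steps for what steps 1 and 2 do in two. The biaryl bond must be made as an aryl–cyclobutene bond next to three ortho oxygens, and ring F is again untouched.
- Comparison: this road is better than step 2 in regiochemical certainty for 5. The chosen plan sets against it brevity and a symmetric precursor that can be recovered and recycled. It also uses cyclobutenone ring expansion at ring F, where no short classical alternative exists, and not at ring B, where one does.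

**Alternative 3:** The cut is at the A1–A6 and E1–E6 bonds, so that both outer rings arise late from pyrones.
- Forward key step: NaOMe in hot methanol opens both lactones of the bis(pyronylmethyl) compound A6. Each benzylic carbon then attacks its ester carbon in a Claisen-type closure, and aromatisation gives A5 with free hydroxyls at A2, A6, E2 and E6.
- Merits: the route is biomimetic and closes two rings in one operation. The tetra-ortho-oxygenated biaryl bonds are never made by coupling, and the free hydroxyls do no harm because all ethers are cleaved next.
- Weak points: A6 already contains ring F on the hindered C2 oxygen, so the most difficult bond must be made earlier by other means. Rings B and D must each receive a pyronylmethyl group at a position flanked by two methoxy groups. The opened keto ester can also be deprotonated at its other methylene and simply re-close to the pyrone. The sequence to A6 is long and linear.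
- Comparison: this road forms two rings in its key step against one in the chosen plan. The chosen plan obtains the biaryl in one step from 1, so the biaryl bond is not where help is needed, and it spends its key step on the ether at C2.

Key step: step 11

## Route

Notation: Ar = 2,2',4,4',6,6'-hexamethoxybiphenyl-3-yl, and ArO is this group bound through oxygen at its position 3.

Assumption: 3,5-difluoro-4-nitroanisole and diisopropyl squarate are taken as purchasable. Phenoxide salts formed by simple deprotonation (steps 3 and 6) and the boron aryloxides of step 12 are treated as the ionised or bound form of the parent compound and are not numbered.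

Step 1
Reactants: 1 1,3,5-trimethoxybenzene (two molecules)
Product: 2 2,2',4,4',6,6'-hexamethoxybiphenyl
Conditions: FeCl3 (anhydrous, 1 equiv), CH2Cl2, 0 °C → rt; MeOH quench
Reagents that add atoms: none
Why: Scholl-type oxidative dehydrodimerisation: FeCl3 (trivalent iron) oxidises the arene to its radical cation, which a second arene attacks; all ring C–H positions of 1 are equivalent, so only one biaryl can form, and one equivalent of oxidant limits chlorination and oligomer formation.

Step 2
Reactants: 2 2,2',4,4',6,6'-hexamethoxybiphenyl
Product: 5 2,2',4,4',6,6'-hexamethoxybiphenyl-3-ol, via aryllithium 3 (not isolated), via dimethyl arylboronate 4 (not isolated)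
Conditions: n-BuLi (1.0 equiv), TMEDA, THF, 0 °C; B(OMe)3, −78 °C → rt; 30% H2O2, AcOH, 0 °C → rt
Reagents that add atoms: hydrogen peroxide, OO
Why: Directed ortho-lithiation at a C–H flanked by two methoxy groups, borylation and oxidative 1,2-shift of the aryl group from boron to oxygen; the four C–H sites of 2 are equivalent, so one equivalent of base should favour the mono-phenol and unreacted 2 can be returned to the step.

Step 3
Reactants: 5 2,2',4,4',6,6'-hexamethoxybiphenyl-3-ol (2.2 equiv) and 6 3,5-difluoro-4-nitroanisole
Product: 7 2,6-bis(ArO)-4-methoxy-1-nitrobenzene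
Conditions: Cs2CO3, DMSO, 70 °C, argon
Reagents that add atoms: none
Why: Double nucleophilic aromatic substitution (SNAr): both fluorides are ortho to the nitro group, the electron-rich phenoxide of 5 adds through the Meisenheimer complex despite its two ortho methoxy groups, and the para methoxy group is a far poorer leaving group than fluoride.

Step 4
Reactants: 7 2,6-bis(ArO)-4-methoxy-1-nitrobenzene
Product: 8 2,6-bis(ArO)-4-methoxyaniline
Conditions: H2 (1 atm), palladium on carbon (Pd/C), EtOAc–MeOH, rt
Reagents that add atoms: none
Why: Catalytic hydrogenation of an aryl nitro group; the molecule holds no benzyl ether, halide or alkene that could be reduced alongside.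

Step 5
Reactants: 8 2,6-bis(ArO)-4-methoxyaniline
Product: 10 2,6-bis(ArO)-4-methoxyphenol, via diazonium tetrafluoroborate 9 (not isolated)
Conditions: t-BuONO (1.0 equiv), HBF4·OEt2, THF, −15 °C; then Cu(NO3)2·3H2O (large excess), Cu2O, H2O, rt
Reagents that add atoms: water, O
Why: Diazotisation with an alkyl nitrite followed by copper-mediated hydroxydediazoniation (Sandmeyer-type hydroxylation), a sequence established for ortho-aryloxy anilines: Cu2O (monovalent copper) reduces the diazonium ion to the aryl radical, and Cu(NO3)2 (divalent copper) captures it and delivers hydroxyl from water at room temperature while the copper couple is regenerated. One equivalent of nitrite at low temperature should limit C-nitrosation of the methoxy-rich rings.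

Step 6
Reactants: 10 2,6-bis(ArO)-4-methoxyphenol and 11 trichloroethylene
Product: 12 (E)-1,2-dichlorovinyl ether of 10
Conditions: KH (1.3 equiv), THF, 0 °C; then ClCH=CCl2, 0 °C → rt
Reagents that add atoms: none
Why: The potassium phenoxide adds to dichloroacetylene formed in the flask by dehydrochlorination of trichloroethylene, and anti addition with protonation gives the (E)-dichlorovinyl ether; the electrophile is small enough to reach the oxygen between the two biaryloxy groups.

Step 7
Reactants: 12 (E)-1,2-dichlorovinyl ether of 10
Product: 15 2-(ethynyloxy)-5-methoxy-1,3-bis(ArO)benzene, via chloroethynyl ether 13 (not isolated), via lithium acetylide 14 (not isolated)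
Conditions: n-BuLi (2.2 equiv), THF, −78 → −40 °C; MeOH, −78 °C
Reagents that add atoms: none
Why: Syn elimination of HCl gives chloroalkyne 13, chlorine–lithium exchange gives acetylide 14 and protonation gives the terminal ynol ether (the trichloroethylene route to ynol ethers); at −78 °C deprotonation of the vinyl C–H should outrun lithiation of the methoxyarenes, and 15 is to be kept cold and carried directly into step 11.

Step 8
Reactants: 16 diisopropyl squarate (3,4-diisopropoxycyclobut-3-ene-1,2-dione)
Product: 18 3-isopropoxycyclobut-3-ene-1,2-dione, via 4-hydroxy-2,3-diisopropoxycyclobutenone 17 (not isolated)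
Conditions: LiAlH(Ot-Bu)3, THF, −78 °C; aq. HCl work-up; then conc. HCl, CH2Cl2, rt
Reagents that add atoms: none
Why: The bulky hydride adds 1,2 to one of the two equivalent vinylogous ester carbonyls of the squarate, and acid converts racemic hydroxy enone 17 into the semisquarate by loss of isopropanol, the established route to 3-alkoxycyclobutenediones.

Step 9
Reactants: 18 3-isopropoxycyclobut-3-ene-1,2-dione
Product: 19 4-hydroxy-3-isopropoxycyclobut-2-en-1-one (racemic)
Conditions: LiAlH(Ot-Bu)3 (1.0 equiv), THF, −78 °C; H2O, pH 7 buffer
Reagents that add atoms: none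
Why: 1,2-Reduction of the more electrophilic ketone carbonyl, the one next to the alkoxy-bearing carbon and not part of the vinylogous ester, which is the site that organolithium reagents attack in semisquarates; the new stereocentre forms as a racemate, which is immaterial because it is erased in step 11, and the neutral work-up avoids acid-induced loss of isopropanol.

Step 10
Reactants: 19 4-hydroxy-3-isopropoxycyclobut-2-en-1-one (racemic)
Product: 20 3-isopropoxy-4-methoxycyclobut-2-en-1-one (racemic)
Conditions: MeI, Ag2O, 4 Å molecular sieves, MeCN, rt, dark
Reagents that add atoms: iodomethane, CI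
Why: Purdie methylation under near-neutral conditions, the usual way to cap a 4-hydroxycyclobutenone without opening the ring; the C4–H is not acidic because its enolate would be a cyclobutadiene, so the racemic centre is untouched.

Step 11
Reactants: 15 2-(ethynyloxy)-5-methoxy-1,3-bis(ArO)benzene and 20 3-isopropoxy-4-methoxycyclobut-2-en-1-one (racemic, 1.5 equiv)
Product: 25 5-[2,6-bis(ArO)-4-methoxyphenoxy]-3-isopropoxy-2-methoxyphenol, via vinylketene 21 (not isolated), via vinylcyclobutenone adduct 22 (not isolated), via dienylketene 23 (not isolated), via cyclohexadienone 24 (not isolated)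
Conditions: toluene (degassed), 80 → 110 °C, argon, sealed vessel
Reagents that add atoms: none
Why: Proposed new method: heat opens 20 by a conrotatory 4π ring opening, the 4-methoxy group turning outward, to dialkoxyvinylketene 21, and the electron-rich terminal carbon of ynol ether 15 attacks the ketene carbonyl carbon in a regioselective (2+2) cycloaddition that forms F2–F3 and F1–F6 and gives 22. A second 4π opening of 22 gives dienylketene 23, which closes ring F by a thermal disrotatory 6π electrocyclisation (re-forming the F3–F4 bond) to dienone 24, and enolisation gives phenol 25. The closest known reaction type is the Danheiser benzannulation of cyclobutenones with alkyl and silyl ynol ethers to resorcinol monoethers; an aryl ethynyl ether paired with a 4-alkoxycyclobutenone has not been shown. No stereocentre is created, since the racemic centre of 20 and those of 22 and 24 are lost on aromatisation. The one selectivity needed is the orientation of ketene and alkyne, and the oxygen-polarised triple bond secures it by placing the aryloxy carbon meta to the new hydroxyl (F1) and the alkyne CH at F2. The aryl ynol ether has no hydrogen beta to oxygen on the aryl side and so cannot lose ketene by a retro-ene path, and the two flanking biaryloxy groups should shield it from self-condensation. The alkyl aryl ethers and diaryl ethers are inert to neutral thermolysis.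

Step 12
Reactants: 25 5-[2,6-bis(ArO)-4-methoxyphenoxy]-3-isopropoxy-2-methoxyphenol
Product: 26 5-{2,6-bis[(2,2',4,4',6,6'-hexahydroxybiphenyl-3-yl)oxy]-4-hydroxyphenoxy}benzene-1,2,3-triol (CNP0279880.0)
Conditions: BBr3 (excess), CH2Cl2, −78 °C → rt, argon; then H2O, 0 °C
Reagents that add atoms: none
Why: Lewis acid ether cleavage: BBr3 binds each alkyl aryl ether oxygen and bromide removes the methyl or isopropyl group, while diaryl ether and biaryl bonds are inert; hydrolysis of the boron aryloxides releases the sixteen phenols, and argon protects the pyrogallol and phloroglucinol rings from autoxidation.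

## Compound list

1 | 1,3,5-trimethoxybenzene | COc1cc(OC)cc(OC)c1 | starting material
2 | 2,2',4,4',6,6'-hexamethoxybiphenyl | COc1cc(OC)c(-c2c(OC)cc(OC)cc2OC)c(OC)c1 | intermediate
3 | 3-lithio-2,2',4,4',6,6'-hexamethoxybiphenyl | [Li]c1c(OC)cc(OC)c(-c2c(OC)cc(OC)cc2OC)c1OC | intermediate
4 | dimethyl (2,2',4,4',6,6'-hexamethoxybiphenyl-3-yl)boronate | COB(OC)c1c(OC)cc(OC)c(-c2c(OC)cc(OC)cc2OC)c1OC | intermediate
5 | 2,2',4,4',6,6'-hexamethoxybiphenyl-3-ol | Oc1c(OC)cc(OC)c(-c2c(OC)cc(OC)cc2OC)c1OC | intermediate
6 | 3,5-difluoro-4-nitroanisole | COc1cc(F)c([N+](=O)[O-])c(F)c1 | starting material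
7 | 2,6-bis(ArO)-4-methoxy-1-nitrobenzene | COc1cc(Oc2c(OC)cc(OC)c(-c3c(OC)cc(OC)cc3OC)c2OC)c([N+](=O)[O-])c(Oc2c(OC)cc(OC)c(-c3c(OC)cc(OC)cc3OC)c2OC)c1 | intermediate
8 | 2,6-bis(ArO)-4-methoxyaniline | COc1cc(Oc2c(OC)cc(OC)c(-c3c(OC)cc(OC)cc3OC)c2OC)c(N)c(Oc2c(OC)cc(OC)c(-c3c(OC)cc(OC)cc3OC)c2OC)c1 | intermediate
9 | 2,6-bis(ArO)-4-methoxybenzenediazonium tetrafluoroborate | COc1cc(Oc2c(OC)cc(OC)c(-c3c(OC)cc(OC)cc3OC)c2OC)c([N+]#N)c(Oc2c(OC)cc(OC)c(-c3c(OC)cc(OC)cc3OC)c2OC)c1.F[B-](F)(F)F | intermediate
10 | 2,6-bis(ArO)-4-methoxyphenol | COc1cc(Oc2c(OC)cc(OC)c(-c3c(OC)cc(OC)cc3OC)c2OC)c(O)c(Oc2c(OC)cc(OC)c(-c3c(OC)cc(OC)cc3OC)c2OC)c1 | intermediate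
11 | trichloroethylene | ClC=C(Cl)Cl | starting material
12 | 2-{[(E)-1,2-dichlorovinyl]oxy}-5-methoxy-1,3-bis(ArO)benzene | COc1cc(Oc2c(OC)cc(OC)c(-c3c(OC)cc(OC)cc3OC)c2OC)c(O/C(Cl)=C\Cl)c(Oc2c(OC)cc(OC)c(-c3c(OC)cc(OC)cc3OC)c2OC)c1 | intermediate
13 | 2-[(chloroethynyl)oxy]-5-methoxy-1,3-bis(ArO)benzene | COc1cc(Oc2c(OC)cc(OC)c(-c3c(OC)cc(OC)cc3OC)c2OC)c(OC#CCl)c(Oc2c(OC)cc(OC)c(-c3c(OC)cc(OC)cc3OC)c2OC)c1 | intermediate
14 | lithium acetylide of 15, {[2,6-bis(ArO)-4-methoxyphenoxy]ethynyl}lithium | COc1cc(Oc2c(OC)cc(OC)c(-c3c(OC)cc(OC)cc3OC)c2OC)c(OC#C[Li])c(Oc2c(OC)cc(OC)c(-c3c(OC)cc(OC)cc3OC)c2OC)c1 | intermediate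
15 | 2-(ethynyloxy)-5-methoxy-1,3-bis(ArO)benzene | COc1cc(Oc2c(OC)cc(OC)c(-c3c(OC)cc(OC)cc3OC)c2OC)c(OC#C)c(Oc2c(OC)cc(OC)c(-c3c(OC)cc(OC)cc3OC)c2OC)c1 | intermediate
16 | diisopropyl squarate (3,4-diisopropoxycyclobut-3-ene-1,2-dione) | CC(C)OC1=C(OC(C)C)C(=O)C1=O | starting material
17 | 4-hydroxy-2,3-diisopropoxycyclobut-2-en-1-one (racemic) | CC(C)OC1=C(OC(C)C)C(O)C1=O | intermediate
18 | 3-isopropoxycyclobut-3-ene-1,2-dione | CC(C)OC1=CC(=O)C1=O | intermediate
19 | 4-hydroxy-3-isopropoxycyclobut-2-en-1-one (racemic) | CC(C)OC1=CC(=O)C1O | intermediate
20 | 3-isopropoxy-4-methoxycyclobut-2-en-1-one (racemic) | CC(C)OC1=CC(=O)C1OC | intermediate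
21 | (Z)-3-isopropoxy-4-methoxybuta-1,3-dien-1-one | O=C=C/C(OC(C)C)=C/OC | intermediate
22 | 3-[2,6-bis(ArO)-4-methoxyphenoxy]-4-[(Z)-1-isopropoxy-2-methoxyvinyl]cyclobut-2-en-1-one (racemic) | COc1cc(Oc2c(OC)cc(OC)c(-c3c(OC)cc(OC)cc3OC)c2OC)c(OC2=CC(=O)C2/C(OC(C)C)=C/OC)c(Oc2c(OC)cc(OC)c(-c3c(OC)cc(OC)cc3OC)c2OC)c1 | intermediate
23 | (3E,5Z)-3-[2,6-bis(ArO)-4-methoxyphenoxy]-5-isopropoxy-6-methoxyhexa-1,3,5-trien-1-one | COc1cc(Oc2c(OC)cc(OC)c(-c3c(OC)cc(OC)cc3OC)c2OC)c(O/C(C=C=O)=C/C(OC(C)C)=C/OC)c(Oc2c(OC)cc(OC)c(-c3c(OC)cc(OC)cc3OC)c2OC)c1 | intermediate
24 | 3-[2,6-bis(ArO)-4-methoxyphenoxy]-5-isopropoxy-6-methoxycyclohexa-2,4-dien-1-one (racemic) | COc1cc(Oc2c(OC)cc(OC)c(-c3c(OC)cc(OC)cc3OC)c2OC)c(OC2=CC(=O)C(OC)C(OC(C)C)=C2)c(Oc2c(OC)cc(OC)c(-c3c(OC)cc(OC)cc3OC)c2OC)c1 | intermediate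
25 | 5-[2,6-bis(ArO)-4-methoxyphenoxy]-3-isopropoxy-2-methoxyphenol | COc1cc(Oc2c(OC)cc(OC)c(-c3c(OC)cc(OC)cc3OC)c2OC)c(Oc2cc(O)c(OC)c(OC(C)C)c2)c(Oc2c(OC)cc(OC)c(-c3c(OC)cc(OC)cc3OC)c2OC)c1 | intermediate
26 | 5-{2,6-bis[(2,2',4,4',6,6'-hexahydroxybiphenyl-3-yl)oxy]-4-hydroxyphenoxy}benzene-1,2,3-triol (CNP0279880.0) | Oc1cc(O)c(-c2c(O)cc(O)c(Oc3cc(O)cc(Oc4c(O)cc(O)c(-c5c(O)cc(O)cc5O)c4O)c3Oc3cc(O)c(O)c(O)c3)c2O)c(O)c1 | target

## Step count and least certain steps

Total: 12 steps. Longest linear sequence: 9 steps (steps 1 to 7, then 11 and 12). The cyclobutenone branch (steps 8 to 10) joins at step 11.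

**Step 11 (key step).** Two processes threaten it.
- Thermal self-condensation or polymerisation of the terminal ynol ether 15 may be faster than ring opening of 20, whose vinylogous ester stabilisation may push the opening toward the upper end of the temperature range.
- Once the ring is formed, a second vinylketene may acylate the new phenol. Brief methanolysis would reverse this.

The fallback uses known chemistry and forms the C2–O–F1 ether directly. It sets out from phenol 10 and returns to the route at 26. Chan–Lam coupling of 10 with 3,4,5-trimethoxyphenylboronic acid (COc1cc(B(O)O)cc(OC)c1OC; Cu(OAc)2, pyridine, 4 Å sieves, CH2Cl2, air, rt), a reaction that tolerates 2,6-disubstituted phenols, should give the hexadecamethyl ether of the target F1. Treatment with BBr3 as in step 12 then gives 26.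

**Step 9.** Hydride delivery may go to the wrong carbonyl, by conjugate addition, or on to the diol. The product may also lose isopropanol on contact with acid. A wrong regiochemistry here would put the oxygens of ring F in the wrong places.

The fallback replaces the squarate line by one (2+2) cycloaddition. It sets out from ynol ether 15 and returns at 26. Methoxyketene, generated from methoxyacetyl chloride and Et3N, adds to ethoxyacetylene to give racemic 3-ethoxy-4-methoxycyclobut-2-en-1-one F2. F2 is heated with 15 as in step 11 to give the 5-ethoxy analogue of 25, 5-[2,6-bis(ArO)-4-methoxyphenoxy]-3-ethoxy-2-methoxyphenol F3. BBr3 then gives 26.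

**Step 5.** The nitrosating agent may attack or oxidise the methoxy-rich rings instead of the hindered amine. The aryl radical may also be diverted by attack on a flanking ring or by hydrogen abstraction before copper delivers the hydroxyl.

The fallback avoids nitrogen altogether. It sets out from biaryl phenol 5 and returns at 10. Double SNAr of 5 on 2,6-difluoro-4-methoxybenzaldehyde (COc1cc(F)c(C=O)c(F)c1; K2CO3, DMAc, 120 °C) gives 2,6-bis(ArO)-4-methoxybenzaldehyde F4. Baeyer–Villiger oxidation (mCPBA, CH2Cl2) gives 2,6-bis(ArO)-4-methoxyphenyl formate F5, and K2CO3 in MeOH releases 10.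

**Step 2.** Lithiation may proceed to the dilithio species or stop short, since four positions are equivalent, and this lowers the return of mono-phenol.

The fallback changes the functionalisation from metalation to electrophilic substitution. It sets out from 2 and returns at 5. Vilsmeier–Haack formylation (POCl3, DMF) gives 2,2',4,4',6,6'-hexamethoxybiphenyl-3-carbaldehyde F6, which separates easily from 2. Baeyer–Villiger oxidation gives 2,2',4,4',6,6'-hexamethoxybiphenyl-3-yl formate F7, and methanolysis gives 5.

**Step 12.** Cleavage of fifteen ethers may stop at partly alkylated congeners that are hard to separate, and the free polyphenol may autoxidise during isolation.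

The fallback isolates the product as a stable derivative. It sets out from 25 and returns at 26. The crude product of BBr3 treatment is acetylated (Ac2O, pyridine) to the hexadecaacetate of the target F8, which can be purified on silica in air. Acid methanolysis (HCl in MeOH, argon) then releases 26 free of base.

## Further compounds

F1 | step 11 | 2-(3,4,5-trimethoxyphenoxy)-5-methoxy-1,3-bis(ArO)benzene (hexadecamethyl ether of the target) | COc1cc(Oc2c(OC)cc(OC)c(-c3c(OC)cc(OC)cc3OC)c2OC)c(Oc2cc(OC)c(OC)c(OC)c2)c(Oc2c(OC)cc(OC)c(-c3c(OC)cc(OC)cc3OC)c2OC)c1
F2 | step 9 | 3-ethoxy-4-methoxycyclobut-2-en-1-one (racemic) | CCOC1=CC(=O)C1OC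
F3 | step 9 | 5-[2,6-bis(ArO)-4-methoxyphenoxy]-3-ethoxy-2-methoxyphenol | COc1cc(Oc2c(OC)cc(OC)c(-c3c(OC)cc(OC)cc3OC)c2OC)c(Oc2cc(O)c(OC)c(OCC)c2)c(Oc2c(OC)cc(OC)c(-c3c(OC)cc(OC)cc3OC)c2OC)c1
F4 | step 5 | 2,6-bis(ArO)-4-methoxybenzaldehyde | COc1cc(Oc2c(OC)cc(OC)c(-c3c(OC)cc(OC)cc3OC)c2OC)c(C=O)c(Oc2c(OC)cc(OC)c(-c3c(OC)cc(OC)cc3OC)c2OC)c1
F5 | step 5 | 2,6-bis(ArO)-4-methoxyphenyl formate | COc1cc(Oc2c(OC)cc(OC)c(-c3c(OC)cc(OC)cc3OC)c2OC)c(OC=O)c(Oc2c(OC)cc(OC)c(-c3c(OC)cc(OC)cc3OC)c2OC)c1
F6 | step 2 | 2,2',4,4',6,6'-hexamethoxybiphenyl-3-carbaldehyde | O=Cc1c(OC)cc(OC)c(-c2c(OC)cc(OC)cc2OC)c1OC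
F7 | step 2 | 2,2',4,4',6,6'-hexamethoxybiphenyl-3-yl formate | O=COc1c(OC)cc(OC)c(-c2c(OC)cc(OC)cc2OC)c1OC
F8 | step 12 | hexadecaacetate of 26 | CC(=O)Oc1cc(OC(C)=O)c(-c2c(OC(C)=O)cc(OC(C)=O)c(Oc3cc(OC(C)=O)cc(Oc4c(OC(C)=O)cc(OC(C)=O)c(-c5c(OC(C)=O)cc(OC(C)=O)cc5OC(C)=O)c4OC(C)=O)c3Oc3cc(OC(C)=O)c(OC(C)=O)c(OC(C)=O)c3)c2OC(C)=O)c(OC(C)=O)c1
A1 | alternative 1 | 2,6-bis(ArO)-1,4-benzoquinone | O=C1C=C(Oc2c(OC)cc(OC)c(-c3c(OC)cc(OC)cc3OC)c2OC)C(=O)C(Oc2c(OC)cc(OC)c(-c3c(OC)cc(OC)cc3OC)c2OC)=C1
A2 | alternative 1 | 2,6-dichloro-1,4-benzoquinone | O=C1C=C(Cl)C(=O)C(Cl)=C1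
A3 | alternative 2 | 2',4,4',6,6'-pentamethoxy-5-(methoxymethoxy)biphenyl-2-ol (biaryl with free B2 hydroxyl and acetal-protected B5 oxygen) | COCOc1c(OC)cc(O)c(-c2c(OC)cc(OC)cc2OC)c1OC
A4 | alternative 2 | 3-methoxy-4-(methoxymethoxy)-4-(1-methoxyvinyl)-2-(2,4,6-trimethoxyphenyl)cyclobut-2-en-1-one (racemic) | COCOC1(C(=C)OC)C(OC)=C(c2c(OC)cc(OC)cc2OC)C1=O
A5 | alternative 3 | dodecamethyl ether of the target with free A2, A6, E2 and E6 hydroxyls | COc1cc(Oc2c(OC)cc(OC)c(-c3c(O)cc(OC)cc3O)c2OC)c(Oc2cc(OC)c(OC)c(OC)c2)c(Oc2c(OC)cc(OC)c(-c3c(O)cc(OC)cc3O)c2OC)c1
A6 | alternative 3 | bis(pyronylmethyl) precursor: analogue of A5 in which rings A and E are each replaced by a (4-methoxy-2-oxo-2H-pyran-6-yl)methyl group | COc1cc(Oc2c(OC)cc(OC)c(Cc3cc(OC)cc(=O)o3)c2OC)c(Oc2cc(OC)c(OC)c(OC)c2)c(Oc2c(OC)cc(OC)c(Cc3cc(OC)cc(=O)o3)c2OC)c1
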